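(The numbers in the tables come from a simulation for substances that don't exist; scatter was added.)

Whatever happens in these flasks, the solid reagent charged stays counted: it is still solid, dissolved as partner, or has become left-handed product, right-handed product or decomposed reagent.

| flask | left-handed substrate | right-handed substrate | solid reagent | temperature | remark | time |
|---|---|---|---|---|---|---|
| south | 5.0 × 10⁻⁴ M | 5.0 × 10⁻⁴ M | 0.34 mM | −25 °C | run made earlier |  |
| north-east | 5.0 × 10⁻⁴ M | 5.0 × 10⁻⁴ M | 0.75 mM | 18 °C | run made earlier |  |
| beta | 5.0 × 10⁻⁴ M | 5.0 × 10⁻⁴ M | 0.500 mM | 55 °C |  | 2.0 min |
| zeta | 5.0 × 10⁻⁴ M | 5.0 × 10⁻⁴ M | 0.500 mM | 30 °C |  | 2.0 min |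
| eta | 5.0 × 10⁻⁴ M | 5.0 × 10⁻⁴ M | 0.500 mM | −20 °C |  | 2.0 min |
| epsilon | 5.0 × 10⁻⁴ M | 5.0 × 10⁻⁴ M | 0.500 mM | 5 °C |  | 2.0 min |

- south (time / min: left-handed product / %): 8.00: 17.1; 20.0: 21.2; 40.0: 20.8; 50.0: 20.5; 80.0: 21.4; 120: 19.6
- north-east (time / min: left-handed product / %): 1.00: 18.2; 2.00: 30.7; 4.00: 30.2; 6.00: 29.0; 8.00: 29.7; 12.0: 28.3; 15.0: 29.7

(scatter of a reading: 1 percentage point)

- partner is single-handed; left-handed substrate and right-handed substrate are mirror images of each other, charged as a racemate, each of them at the stated concentration
- solid reagent is a solid; its amount is given per volume of the solution
- reactions considered so far: partner + left-handed substrate -> left-handed product; partner + right-handed substrate -> right-handed product; solid reagent <-> partner; partner -> decomposed reagent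
- at the start none of the solid reagent is in solution
- the handed part of partner does not stay in what it makes, so the products of the two hands are mirror images too

- which flask leads in amount of left-handed product, in percent of the left-handed substrate and right-handed substrate together charged ("all alike" within 1.5 percentage points) (beta / zeta / eta / epsilon / all alike)
- how much left-handed product is there at the end, in percent of the left-handed substrate and right-handed substrate together charged: beta
- how much left-handed product is there at the end, in percent of the left-handed substrate and right-handed substrate together charged: zeta
- how much left-handed product is there at the end, in percent of the left-handed substrate and right-handed substrate together charged: eta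
- how much left-handed product is there at the end, in percent of the left-handed substrate and right-handed substrate together charged: epsilon

I read the plateaus first: the south run levels at 20.7% and the north-east run at 29.6%. Turned into concentration and divided by the charged c(solid reagent), they give 0.609 and 0.395. I call this number the capture, the share of the solid reagent charged that ends as left-handed product. The fraction left for everything else is one minus the capture, so I work with the odds, capture over that fraction, and assume their logarithm runs straight in temperature, although the two runs differ in c(solid reagent) as well, which makes this a rough reckoning. Epsilon then gets a capture of 0.459, zeta 0.338, beta 0.236 and eta 0.584. As plateaus these are 22.9%, 16.9%, 11.8% and 29.2%.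

One number is not enough, though. The south run still reads 17.1% at 8.00 min, below its plateau, and eta lies close to that run in temperature, so I expect eta well under its plateau at 2.0 min. The north-east run is on its plateau at 2.00 min. I therefore commit to epsilon as the leader, provided it finishes.

The forecast says zeta, with 17% in beta, 19.5% in zeta, 13% in eta and 18% in epsilon: “Cold flasks are cut off by time, hot ones by waste”.

The flasks give 9.87% in beta, 17.3% in zeta, 11.1% in eta and 24.8% in epsilon, so epsilon leads, and its capture of 0.496 lies between the readings 0.395 and 0.609.

    partner + left-handed substrate → left-handed product (k = 120 /M/s, Ea = 47.0 kJ/mol)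
    partner + right-handed substrate → right-handed product (k = 45.0 /M/s, Ea = 43.0 kJ/mol)
    solid reagent ⇌ partner, rate k3*(cs3 - [partner]) while solid is left; crystals form when [partner] > cs3 (solubility = 0.200 mM, k = 0.0390 /s)
    partner → decomposed reagent (k = 0.0230 /s, Ea = 80.0 kJ/mol)
    (constants at 5 °C)

In epsilon half of the dissolution up to 2.0 min is done by 0.697 min and half of the passing to left-handed product up to that time by 0.816 min, and solid reagent, the limiting reagent, stands at 0% of its own charge at 2.00 min. Eta still holds 33.7% of its own charge of solid reagent at 2.00 min, and after 20.0 min its left-handed product stands at 29.5%, a capture of 0.589 against my 0.584.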